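The numbers in the tables are simulated with made-up constants; scatter was added.

**Balance.** In these closed flasks, starting material, target and what the catalyst holds add up to the charge.

| flask | starting material | partner | free catalyst | remark | time |
|---|---|---|---|---|---|
| epsilon | 1.6 M | 2.08 M | 210 mM | run made earlier |  |
| alpha | 1.6 M | 2.08 M | 480 mM | run made earlier |  |
| gamma | 0.80 M | 2.08 M | 320 mM | run made earlier |  |
| teal | 1.6 M | 2.08 M | 320 mM |  | 6.0 h |
| ochre | 1.6 M | 2.08 M | 320 mM |  | 25 h |

- epsilon (time / h: target / %, starting material / %): 0.833: 2, 86; 2.00: 8, 78; 2.50: 15, 76; 4.00: 18, 70
- alpha (time / h: target / %, starting material / %): 0.833: 7, 65; 2.00: 19, 55; 2.50: 23, 47; 4.00: 32, 40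
- gamma (time / h: target / %, starting material / %): 0.833: 7, 60; 2.00: 20, 45; 2.50: 30, 43; 4.00: 43, 31

(scatter of a reading: 1.5 percentage points)



* which one finishes higher in amount of target, in percent of the starting material charged ("neither" within 2 percentage points) (teal / ochre / neither)
* amount of target at the end, in percent of the starting material charged, teal
* amount of target at the end, in percent of the starting material charged, ochre

**Ceiling.** At the last readings of epsilon and alpha, the held part comes to 0.928 of the catalyst charged. For ochre, a held part of that size gives an estimated ceiling on target of 81.4% of the charge.

**Floor.** Pooled over the three runs, target rate falls between the windows centred at 1.42 h and 3.25 h. Late rate over early rate is a reading, 0.587, and time has dropped out. Scaled to the catalyst charge of teal and ochre, the late rate is 0.0391 /h of the charge. A rate shrinking by that ratio over each equal interval sums to an estimated floor of 33.5% for ochre.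

**Tightening.** Suppose partner consumes itself at second order. Then the rate falls as one over time plus a partner time, which the ratio puts at 1.19 h. The useful quantity is the gain per e-fold, target rate divided by the fractional rate of partner's fall: 17.4% of the charge. Target is this gain times ln(1 + time over partner time). This reckoning gives 31.2% for teal and 53.6% for ochre.

**Forecast.** The forecast says ochre, with 32% for teal and 72% for ochre, noting that “Rates sag somewhat late in the alpha and gamma runs”. Its ochre value lies inside the bracket, above the reckoned value.

**Result.** Teal gives 31.3% and ochre 47.7%, so ochre finishes higher. The main reason for that gap is the difference in time.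

    starting material + free catalyst ⇌ catalyst intermediate A (K = 14.9 /M, k = 0.0918 /M/min)
    2 partner → homo dimer (k = 0.00192 /M/min)
    catalyst intermediate B → free catalyst + target (k = 0.0396 /min)
    partner + catalyst intermediate A ⇌ catalyst intermediate B (K = 0.392 /M, k = 0.0137 /M/min)

**Partner lost.** Ochre ends with 1.1% of its partner and 35% of its starting material: partner is the limiting reagent. Striking out homo dimer formation lifts ochre from 47.7% to 98.3%, so this step is one part of the shortfall. The reckoning from the gain per e-fold stands 6 percentage points above ochre. In the neighbour of teal with 0.83 M of partner, the reckoning keeps 17.4% and stretches partner time to 2.99 h, giving 19.1%; that flask gives 18.3%.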